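The earlier runs and the new flask were computed on assumed constants, noise included.

Fractions of the charge let flasks with different amounts of Q be laid side by side, so I count Q, G and GZ as fractions of the Q charged.

| flask | Q | D | X | temperature | remark | time |
|---|---|---|---|---|---|---|
| spring | 0.80 M | 0.72 M | 0.040 M | 10 °C | run made earlier |  |
| noon | 0.80 M | 0.72 M | 0.060 M | 21 °C | run made earlier |  |
| winter | 1.6 M | 0.72 M | 0.080 M | 10 °C | run made earlier |  |
| amber | 0.80 M | 0.720 M | 0.0800 M | 25 °C |  | 25 h |
| green | 0.80 M | 0.720 M | 0.0800 M | 5 °C |  | 25 h |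

| run | time / h | G / % | GZ / % |
|---|---|---|---|
| spring | 5.00 | 49 | 0 |
| spring | 10.0 | 73 | 0 |
| spring | 15.0 | 85 | 1 |
| spring | 30.0 | 92 | 1 |
| spring | 60.0 | 85 | 9 |
| noon | 6.00 | 93 | 0 |
| noon | 12.0 | 90 | 6 |
| noon | 20.0 | 71 | 6 |
| noon | 25.0 | 66 | 13 |
| noon | 30.0 | 58 | 22 |
| winter | 5.00 | 51 | 1 |
| winter | 15.0 | 84 | 1 |
| winter | 30.0 | 93 | 3 |
| winter | 40.0 | 90 | 4 |
| winter | 60.0 | 83 | 7 |

(scatter of a reading: 2 percentage points)

- what is said of GZ includes J
- J is a solid; its amount is given per volume of the solution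
- steps thought possible: Q -> G; D -> Z; G + Z -> GZ; G + X -> GX; J <-> GZ; G -> E

1. the best flask by amount of G, in percent of the Q charged; "all alike" if 1.5 percentage points covers them all (amber / green / all alike)
2. amount of G at the end, in percent of the Q charged, amber
3. amount of G at the end, in percent of the Q charged, green

Winter holds twice the Q of spring, yet at 5.00 h it reads 51% of G against spring's 49%. So in these two flasks, within the scatter, the fraction made in a given time does not follow the charge, and I take Q → G as first order in Q. Spring's GZ reads 0% at that time, so I let G stand for reacted Q, which gives 0.135 h⁻¹. Noon's 93% at 6.00 h gives 0.443 h⁻¹, but that reading lies near full reaction and is loose. Carrying the logarithm of the constant evenly per degree down to green's 5 °C gives 0.0784 h⁻¹; this is my Q clock, the first-order rate constant of Q → G in green. By this reckoning 14.1% of Q stands in green at 25 h, so I expect G somewhat under 85.9%. Noon, cooler than amber and with less X, already reads G 66% at 25.0 h, so I place amber well below green.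

The forecast names green, with amber at 45% (35% to 56%) and green at 75% (69% to 81%). Its figure of “conversion is about 82% at 25 h” differs from mine.

The simulation names green as the better flask, with more G in green at 78.2% than in amber at 45.1%, each inside the forecast's range.

    Q → G (k = 1.20 h⁻¹, Ea = 101 kJ mol⁻¹)
    D → Z (k = 0.0850 h⁻¹, Ea = 87.0 kJ mol⁻¹)
    G + Z → GZ (k = 0.0490 M⁻¹ h⁻¹, Ea = 86.0 kJ mol⁻¹)
    G + X → GX (k = 0.0450 M⁻¹ h⁻¹, Ea = 68.0 kJ mol⁻¹)
    J ⇌ GZ, rate k5*(cs5 - [GZ]) while solid is left; crystals form when [GZ] > cs5 (solubility = 0.320 M, k = 2.90 h⁻¹)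
    G → E (k = 0.0140 h⁻¹, Ea = 110 kJ mol⁻¹)
    (constants at 25 °C)

Read at 30.1 h, green's G has moved 5 points, and the forecast's high end lies 2.8 percentage points above 78.2%. Green at 25 h holds 20.1% of Q where my clock left 14.1%. The same clock on green read at 6.0 h leaves 62.5% of Q; that neighbouring flask holds 68.1% of Q and 31.8% of G.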